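Read at 15 h, each flask shows what it could turn out in that time, so the reckoning counts how much target a flask makes by then and whether its substrate lasts that long.

| setting | Wednesday's | Thursday's | theta | gamma | eta | delta | alpha |
|---|---|---|---|---|---|---|---|
| substrate | 0.19 M | 0.19 M | 0.15 M | 2.5 M | 0.60 M | 1.2 M | 0.40 M |
| gas | 55 mM (held) | 55 mM (held) | 55 mM (held) | 55 mM (held) | 55 mM (held) | 55 mM (held) | 55 mM (held) |
| initiator | 28 mM | 28 mM | 28 mM | 28 mM | 28 mM | 28 mM | 28 mM |
| temperature | 20 °C | 31 °C | 25 °C | 25 °C | 25 °C | 25 °C | 25 °C |
| remark | run made earlier | run made earlier |  |  |  |  |  |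
| time |  |  | 15 h | 15 h | 15 h | 15 h | 15 h |

| run | time / h | target / % | substrate / % |
|---|---|---|---|
| Wednesday's | 4.00 | 10.8 | 58.0 |
| Wednesday's | 8.00 | 22.9 | 34.2 |
| Wednesday's | 12.0 | 36.4 | 19.8 |
| Wednesday's | 15.0 | 45.8 | 8.9 |
| Thursday's | 4.00 | 11.9 | 36.6 |
| Thursday's | 8.00 | 26.5 | 16.0 |
| Thursday's | 12.0 | 40.3 | 0.2 |
| Thursday's | 15.0 | 39.6 | 0 |

(scatter of a reading: 1 percentage point)

- at the start none of the gas is in solution
- a reading or a percentage of target counts all its forms, free or not

* the flasks by amount of target, in percent of the substrate charged, highest first, at 15 h (theta / gamma / eta / delta / alpha)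
* the amount of target, in percent of the substrate charged of the flask you put first, at 15 h
* the amount of target, in percent of the substrate charged of the flask you put last, at 15 h

Target climbs steadily in both runs: Wednesday's reaches 45.8% at 15.0 h, and Thursday's reaches 40.3% at 12.0 h, where its substrate stands at 0.2% and the target stops. As paces, r, these lie close together in spite of the temperature gap:

r(Wednesday) = 5.80 mM h⁻¹, r(Thursday) = 6.38 mM h⁻¹, mean r = 6.09 mM h⁻¹

Taking the pace as zero order in substrate, that is, as not depending on how much substrate stands, and taking it to hold at 25 °C, which lies between the temperatures of the two runs, the reckoning multiplies it by the time t: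

H = r t = 91.4 mM

This H is the target ceiling, the amount turned out by the time of reading at pace r. Divided by the charges, it gives gamma 3.65%, delta 7.61%, eta 15.2%, alpha 22.8% and theta 60.9%.

The weak link is theta: in both runs substrate also disappears without becoming target, and theta's charge of 0.15 M is less than their 0.19 M. Taking that loss as second order, with constant s, the first reading of each run gives:

s(Wednesday) = 0.708 M⁻¹ h⁻¹, s(Thursday) = 1.85 M⁻¹ h⁻¹, geometric mean s = 1.14 M⁻¹ h⁻¹

Wednesday's remaining 8.9% is reckoned, at its pace, to last to 17.9 h, and Thursday's lasted to 12.0 h, so a flask of their charge at the middle temperature is given a life of 14.7 h. Theta is reckoned as that flask joined late, after the loss alone has taken its substrate down to theta's charge: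

life of theta = 14.7 h − 1.23 h = 13.4 h, target = 54.6%

Alpha, joined earlier, is reckoned to last to 17.1 h, later than the reading, so alpha, eta, delta and gamma are reckoned at the ceiling.

The forecast, theta > alpha > eta > delta > gamma, with 55% (48% to 62%) and 3.6% (2.8% to 4.4%), has the same order as this reckoning and stands a little apart in its numbers, on the ground “That is zero order with almost no temperature dependence, so gas transfer limits it.”

The flasks give theta > alpha > eta > delta > gamma, with theta at 55.3% and gamma at 3.60%.

    initiator → 2 initiating radical (k = 0.00191 h⁻¹, Ea = 114 kJ mol⁻¹)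
    substrate + initiating radical → capped initiator + first chain carrier (k = 42300 M⁻¹ s⁻¹, Ea = 19.0 kJ mol⁻¹)
    coupling partner + first chain carrier → target + second chain carrier (k = 1.08 × 10⁵ M⁻¹ s⁻¹, Ea = 10.0 kJ mol⁻¹)
    substrate + second chain carrier → released group + first chain carrier (k = 2.78 × 10⁷ M⁻¹ h⁻¹, Ea = 32.0 kJ mol⁻¹)
    2 first chain carrier → ended chains (k = 2.00 × 10⁸ M⁻¹ s⁻¹, Ea = 10.0 kJ mol⁻¹)
    gas ⇌ coupling partner, rate k6*(csat - [coupling partner]) (kL = 0.124 h⁻¹)
    coupling partner + target ⇌ idle adduct, settled at all times (K = 46.3 M⁻¹, ΔH = 10.0 kJ mol⁻¹)
    2 substrate → homo dimer (k = 0.502 M⁻¹ h⁻¹, Ea = 59.0 kJ mol⁻¹)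
    (constants at 25 °C)

In gamma at 0.362 h, the conversion into homo dimer uses substrate 380 times as fast as the step of substrate with second chain carrier does, and 99% of the turnover of that conversion up to 15 h is behind it by 7.50 h, while the transfer of gas to coupling partner, the rate-limiting step for target, has half of its turnover done by 7.49 h, with coupling partner at 0.00185 M at 15.0 h against a saturation of 55 mM. Gamma's 90.0 mM of target, all forms counted, stands beside the ceiling of 91.4 mM, and a neighbour of gamma with 0.62 M of substrate, given 14.7% by that ceiling, holds 14.5%.

The numbers in the tables were generated by integration with made-up constants; noise was put on by code.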